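## Retrosynthetic overview

1. Numbering: chromene O1, C2, C3, C4, C4a–C8a; chain Cb (on C2) and Ca (on the cyclohexane); cyclohexane ring A with C1' (quaternary), C2' (=CH2), C3' (CHMe), C4', C5', C6'. The target comes from its chromene-5,8-quinone, and that from a 2,5-dimethoxyquinone carrying a (Z)-alkenyl side chain with the free C2 tertiary alcohol; O1–C8a is closed by intramolecular addition–elimination, so the pyran ring B is formed last.
2. The exocyclic methylene comes from a C2' ketone (Wittig). C3' is set by equilibration next to a C5' carboxyl group that anchors the chair; the carboxyl group is then removed by Barton decarboxylation.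
3. The keto acid comes from the Diels–Alder adduct of a 6-isopropenyl-3,4-dihydro-2H-pyran (diene C4'=C3'–C2'=C1') with a chiral acrylimide (C5'=C6'); bonds C4'–C5' and C1'–C6' form in one step, which closes ring A and sets C1'.
4. Enabling feature: O1 lies δ to C2' along O1–C2–Cb–Ca–C1'–C2'. These six atoms are closed to a temporary dihydropyran, so the C2' ketone becomes a ring enol ether with locked C2'=C1' geometry (Ca outside, methyl inside) and the C2 stereocenter sits on the diene ring. Hydrolysis after the cycloaddition opens this ring again.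
5. The diene comes from a δ-lactone (ketene acetal phosphate, Stille), made from (R)-2-methylglycidol, a methallyl Grignard reagent and an aryl alkyne (Ohira–Bestmann, Sonogashira). Ring order: temporary dihydropyran, ring A, dihydropyran opened, ring B.

Key step: step 11

Remark: (R)-2-methylglycidol is taken as a catalogue compound, and the δ-hydroxy ketones 24–26 are drawn open-chain although they may rest partly as bicyclic hemiketals.

## Route

Step 1
Reactants: 1 (R)-2-methylglycidol; 2 2-methylallylmagnesium chloride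
Product: 3 (2S)-2,5-dimethylhex-5-ene-1,2-diol
Conditions: 2 (3 equiv), CuI (5 mol %), THF, −30 to 0 °C; aq. NH4Cl
Reagents that add atoms: none
Why: Copper-catalysed SN2 opening of the 2,2-disubstituted epoxide at its CH2 terminus by the allylic Grignard reagent (the first equivalent only deprotonates the alcohol) touches no bond of the quaternary carbinol carbon, so its configuration is carried over (R becomes S by priority change only).

Step 2
Reactants: 3 diol
Product: 4 (2S)-2-hydroxy-2,5-dimethylhex-5-enal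
Conditions: SO3·pyridine, DMSO, i-Pr2NEt, CH2Cl2, 0 °C
Reagents that add atoms: none
Why: Parikh–Doering (activated DMSO) oxidation takes the primary alcohol to the aldehyde, leaves the tertiary alcohol alone and cannot cleave the 1,2-diol; the quaternary α-carbon cannot epimerise.

Step 3
Reactants: 4 hydroxy aldehyde
Product: 5 (3S)-3,6-dimethylhept-6-en-1-yn-3-ol
Conditions: Ohira–Bestmann reagent (1.3 equiv), K2CO3, MeOH, 0 °C to rt
Reagents that add atoms: dimethyl (1-diazo-2-oxopropyl)phosphonate, CC(=O)C(=[N+]=[N-])P(=O)(OC)OC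
Why: Seyferth–Gilbert homologation in the Ohira–Bestmann variant runs under mild carbonate conditions that tolerate the free tertiary alcohol, and the fully substituted α-carbon keeps its configuration.

Step 4
Reactants: 6 1,2,4,5-tetramethoxybenzene
Product: 8 3-iodo-1,2,4,5-tetramethoxybenzene, via aryllithium 7 (not isolated)
Conditions: n-BuLi, THF, 0 °C to rt; then I2, −78 °C to rt
Reagents that add atoms: iodine, II
Why: Directed ortho-lithiation between two methoxy groups of the symmetric arene, then iodinolysis, should give a single aryl iodide.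

Step 5
Reactants: 5 alkynol; 8 aryl iodide
Product: 9 (3S)-3,6-dimethyl-1-(2,3,5,6-tetramethoxyphenyl)hept-6-en-1-yn-3-ol
Conditions: PdCl2(PPh3)2 (3 mol %), CuI (5 mol %), Et3N, THF, 55 °C
Reagents that add atoms: none
Why: Sonogashira coupling of a terminal tertiary propargylic alcohol with an aryl iodide is routine, and the hindered internal alkyne it gives is inert in the next hydroboration.

Step 6
Reactants: 9 aryl alkynol
Product: 11 (5S)-2,5-dimethyl-7-(2,3,5,6-tetramethoxyphenyl)hept-6-yne-1,5-diol (C2 epimer mixture), via B-alkyl-9-BBN adduct 10 (not isolated)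
Conditions: 9-BBN (2.5 equiv), THF, 0 °C to rt; then NaOH, H2O2, 0 °C to rt
Reagents that add atoms: hydrogen peroxide, OO
Why: Anti-Markovnikov hydroboration–oxidation with 9-BBN is much faster at a 1,1-disubstituted terminal alkene than at a hindered internal alkyne; the new stereocenter is uncontrolled, which does not matter because it becomes sp2 in step 8.

Step 7
Reactants: 11 diol
Product: 13 (6S)-3,6-dimethyl-6-[(2,3,5,6-tetramethoxyphenyl)ethynyl]oxan-2-one (C3 epimer mixture), via lactol 12 (not isolated)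
Conditions: n-Pr4N[RuO4] (5 mol %), N-methylmorpholine N-oxide (3 equiv), 4 Å molecular sieves, CH2Cl2, rt
Reagents that add atoms: none
Why: Ley–Griffith oxidation of the 1,5-diol gives the aldehyde, which the tertiary alcohol traps as a six-membered lactol that is oxidised on to the δ-lactone.

Step 8
Reactants: 13 lactone
Product: 15 (2S)-2,5-dimethyl-2-[(2,3,5,6-tetramethoxyphenyl)ethynyl]-3,4-dihydro-2H-pyran-6-yl diphenyl phosphate, via potassium enolate 14 (not isolated)
Conditions: KN(SiMe3)2, THF/HMPA, −78 °C; then (PhO)2P(O)Cl, −78 °C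
Reagents that add atoms: diphenyl chlorophosphate, O=P(Cl)(Oc1ccccc1)Oc1ccccc1
Why: Enolisation of the lactone and O-phosphorylation (lactone-derived ketene acetal phosphate chemistry) turns the carbonyl carbon into a cross-coupling site and erases the uncontrolled α-stereocenter.

Step 9
Reactants: 15 ketene acetal phosphate; 16 tributyl(prop-1-en-2-yl)stannane
Product: 17 (2S)-2,5-dimethyl-6-(prop-1-en-2-yl)-2-[(2,3,5,6-tetramethoxyphenyl)ethynyl]-3,4-dihydro-2H-pyran
Conditions: Pd(PPh3)4 (5 mol %), LiCl (3 equiv), THF, 65 °C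
Reagents that add atoms: none
Why: Stille coupling of the ketene acetal phosphate with the isopropenylstannane installs the 2-oxy-1,3-diene, whose enol ether geometry is fixed by the ring.

Step 10
Reactants: 18 (4S)-4-benzyl-1,3-oxazolidin-2-one; 19 acryloyl chloride
Product: 21 (4S)-4-benzyl-3-(prop-2-enoyl)-1,3-oxazolidin-2-one, via lithium oxazolidinonide 20 (not isolated)
Conditions: n-BuLi, THF, −78 °C; then 19, −78 to 0 °C
Reagents that add atoms: none
Why: N-acylation of the lithiated Evans oxazolidinone with the acid chloride at low temperature gives the chiral dienophile.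

Step 11
Reactants: 17 diene; 21 acrylimide
Product: 22 (4S)-4-benzyl-3-{(2S,4aS,6S)-2,4a,8-trimethyl-2-[(2,3,5,6-tetramethoxyphenyl)ethynyl]-3,4,4a,5,6,7-hexahydro-2H-chromene-6-carbonyl}-1,3-oxazolidin-2-one (acyl group cis to ring carbon C4 and trans to the 4a-methyl)
Conditions: 21 (1.1 equiv), Et2AlCl (1.4 equiv), CH2Cl2, −78 to −40 °C; aq. NaHCO3
Reagents that add atoms: none
Why: Et2AlCl turns 21 into the cationic, chelated s-cis imide, to which the 2-oxy-diene should add by a concerted but strongly asynchronous endo Diels–Alder reaction (bond C1'–C6' leading, C4'–C5' following), so ring A is closed by one intermolecular [4+2] cycloaddition and not by a separate cyclisation. The closest known reaction type is the auxiliary-controlled, aluminium-promoted Diels–Alder reaction of N-acryloyl oxazolidinones with 2-oxygenated and semicyclic dienes. C5' is controlled by the auxiliary: the benzyl group shields the α-Re face of the dienophile, so the diene bonds to the α-Si face. C1' follows from the endo topology together with the ring-locked enol ether geometry (Ca outside, methyl inside), which places the acyl group cis to Ca and trans to the C1' methyl. The substrate should act in the same direction, because the slim alkynyl group at C2 sits axial on the half-chair dihydropyran and the dienophile enters on the opposite face. The step needs para regioselectivity (C1' to the β-carbon, acyl at C5'), which the ring oxygen on C2' secures by making C1' the nucleophilic diene terminus, helped by the small size of the β-CH2.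

Step 12
Reactants: 22 cycloadduct
Product: 25 (1S,3S,5R)-3-[(3S)-3-hydroxy-3-methyl-5-(2,3,5,6-tetramethoxyphenyl)pent-4-yn-1-yl]-3,5-dimethyl-4-oxocyclohexane-1-carboxylic acid, via lithium carboxylate 23 (not isolated), via keto acid epimer mixture 24 (not isolated)
Conditions: LiOH, H2O2, THF/H2O, 0 °C; Na2SO3; then 1 M HCl, THF, 0 °C to rt; then K2CO3, MeOH, rt; acidify to pH 3
Reagents that add atoms: hydrogen peroxide, OO; water, O
Why: LiOOH cleaves the exocyclic imide carbonyl (Evans auxiliary removal), aqueous acid hydrolyses the enol ether by protonation at C3' and water addition at C2' (opening the temporary dihydropyran without breaking O1–C2), and carbonate equilibration then sets C3', because the non-epimerisable C5' carboxylate and the C1' side chain lock the chair and the C3' methyl goes equatorial (cis to both, trans to the axial C1' methyl) to avoid a syn-diaxial methyl/methyl contact.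

Step 13
Reactants: 25 keto acid
Product: 26 (1S,3S,5R)-3-[(3S,4Z)-3-hydroxy-3-methyl-5-(2,3,5,6-tetramethoxyphenyl)pent-4-en-1-yl]-3,5-dimethyl-4-oxocyclohexane-1-carboxylic acid
Conditions: H2 (1 atm), Pd/CaCO3 poisoned with Pb(OAc)2, quinoline, EtOAc, rt
Reagents that add atoms: none
Why: Lindlar semihydrogenation gives the Z-alkene by syn addition of H2 and is placed before the basic step 14, because a tertiary propargylic alkoxide could undergo retro-alkynylation whereas the allylic one cannot.

Step 14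
Reactants: 26 keto acid
Product: 27 (1S,3S,5R)-3-[(3S,4Z)-3-hydroxy-3-methyl-5-(2,3,5,6-tetramethoxyphenyl)pent-4-en-1-yl]-3,5-dimethyl-4-methylidenecyclohexane-1-carboxylic acid
Conditions: Ph3PCH3Br (6 equiv), KOt-Bu (5.5 equiv), THF/toluene, rt to 60 °C; aq. NaH2PO4
Reagents that add atoms: methyltriphenylphosphonium bromide, C[P+](c1ccccc1)(c1ccccc1)c1ccccc1.[Br-]
Why: Wittig methylenation with excess ylide converts the hindered ketone, and since the C5' carboxylate cannot enolise, any base-induced epimerisation at C3' only returns to the locked equatorial configuration before the carbonyl group is consumed.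

Step 15
Reactants: 27 methylene acid
Product: 29 (1Z,3S)-5-[(1R,3R)-1,3-dimethyl-2-methylidenecyclohexyl]-3-methyl-1-(2,3,5,6-tetramethoxyphenyl)pent-1-en-3-ol, via Barton ester 28 (not isolated)
Conditions: 2-mercaptopyridine N-oxide, DCC, DMAP (cat.), CH2Cl2, 0 °C to rt, dark; then t-BuSH, visible light, rt
Reagents that add atoms: none
Why: Barton reductive decarboxylation generates the secondary C5' radical, which should take hydrogen from the thiol faster than it can add 5-endo to the exocyclic alkene, so the anchor is removed and C5' becomes CH2.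

Step 16
Reactants: 29 tetramethoxyarene
Product: 30 3-{(1Z,3S)-5-[(1R,3R)-1,3-dimethyl-2-methylidenecyclohexyl]-3-hydroxy-3-methylpent-1-en-1-yl}-2,5-dimethoxycyclohexa-2,5-diene-1,4-dione
Conditions: (NH4)2Ce(NO3)6 (2.5 equiv), MeCN/H2O, 0 °C, 15 min
Reagents that add atoms: water, O
Why: Oxidative demethylation of a para-dimethoxy pair gives the 2,5-dimethoxy-1,4-benzoquinone (both para pairs lead to the same quinone), and the isolated alkenes and the tertiary alcohol should survive the short, cold exposure.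

Step 17
Reactants: 30 quinone
Product: 31 (2S)-2-{2-[(1R,3R)-1,3-dimethyl-2-methylidenecyclohexyl]ethyl}-6-methoxy-2-methyl-2H-chromene-5,8-dione
Conditions: Cs2CO3 (0.3 equiv), 4 Å molecular sieves, MeCN, rt
Reagents that add atoms: none
Why: Intramolecular vinylogous transesterification (6-endo-trig conjugate addition of the tertiary alkoxide at the methoxy-bearing quinone carbon, then loss of methoxide) is enforced by the Z-alkene and closes ring B without breaking the carbinol C–O bond, so C2 stays S.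

Step 18
Reactants: 31 chromenequinone
Product: 32 (2S)-2-{2-[(1R,3R)-1,3-dimethyl-2-methylidenecyclohexyl]ethyl}-6-methoxy-2-methyl-2H-chromene-5,8-diol (CNP0247066.1)
Conditions: Na2S2O4, EtOAc/H2O, rt, argon
Reagents that add atoms: none
Why: Dithionite reduction of the 1,4-benzoquinone to the hydroquinone is fast and neutral and should touch neither the alkenes nor the acid-sensitive 2H-chromene.

## Compound list

1 | (R)-2-methylglycidol, [(2R)-2-methyloxiran-2-yl]methanol | C[C@@]1(CO)CO1 | starting material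
2 | 2-methylallylmagnesium chloride | C=C(C)C[Mg]Cl | starting material
3 | (2S)-2,5-dimethylhex-5-ene-1,2-diol | C=C(C)CC[C@@](O)(C)CO | intermediate
4 | (2S)-2-hydroxy-2,5-dimethylhex-5-enal | C=C(C)CC[C@@](O)(C)C=O | intermediate
5 | (3S)-3,6-dimethylhept-6-en-1-yn-3-ol | C=C(C)CC[C@@](O)(C)C#C | intermediate
6 | 1,2,4,5-tetramethoxybenzene | COc1cc(OC)c(OC)cc1OC | starting material
7 | (2,3,5,6-tetramethoxyphenyl)lithium | [Li]c1c(OC)c(OC)cc(OC)c1OC | intermediate (not isolated)
8 | 3-iodo-1,2,4,5-tetramethoxybenzene | COc1cc(OC)c(OC)c(I)c1OC | intermediate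
9 | (3S)-3,6-dimethyl-1-(2,3,5,6-tetramethoxyphenyl)hept-6-en-1-yn-3-ol | C=C(C)CC[C@@](O)(C)C#Cc1c(OC)c(OC)cc(OC)c1OC | intermediate
10 | (3S)-7-(9-borabicyclo[3.3.1]nonan-9-yl)-3,6-dimethyl-1-(2,3,5,6-tetramethoxyphenyl)hept-1-yn-3-ol (C6 epimers) | CC(CB1C2CCCC1CCC2)CC[C@@](O)(C)C#Cc1c(OC)c(OC)cc(OC)c1OC | intermediate (not isolated)
11 | (5S)-2,5-dimethyl-7-(2,3,5,6-tetramethoxyphenyl)hept-6-yne-1,5-diol (C2 epimers) | OCC(C)CC[C@@](O)(C)C#Cc1c(OC)c(OC)cc(OC)c1OC | intermediate
12 | (6S)-3,6-dimethyl-6-[(2,3,5,6-tetramethoxyphenyl)ethynyl]oxan-2-ol (lactol, epimers) | OC1C(C)CC[C@@](O1)(C)C#Cc2c(OC)c(OC)cc(OC)c2OC | intermediate (not isolated)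
13 | (6S)-3,6-dimethyl-6-[(2,3,5,6-tetramethoxyphenyl)ethynyl]oxan-2-one (C3 epimers) | O=C1C(C)CC[C@@](O1)(C)C#Cc2c(OC)c(OC)cc(OC)c2OC | intermediate
14 | potassium (2S)-2,5-dimethyl-2-[(2,3,5,6-tetramethoxyphenyl)ethynyl]-3,4-dihydro-2H-pyran-6-olate | [K+].[O-]C1=C(C)CC[C@@](O1)(C)C#Cc2c(OC)c(OC)cc(OC)c2OC | intermediate (not isolated)
15 | (2S)-2,5-dimethyl-2-[(2,3,5,6-tetramethoxyphenyl)ethynyl]-3,4-dihydro-2H-pyran-6-yl diphenyl phosphate | O=P(Oc1ccccc1)(Oc2ccccc2)OC3=C(C)CC[C@@](O3)(C)C#Cc4c(OC)c(OC)cc(OC)c4OC | intermediate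
16 | tributyl(prop-1-en-2-yl)stannane | C=C(C)[Sn](CCCC)(CCCC)CCCC | starting material
17 | (2S)-2,5-dimethyl-6-(prop-1-en-2-yl)-2-[(2,3,5,6-tetramethoxyphenyl)ethynyl]-3,4-dihydro-2H-pyran | C=C(C)C1=C(C)CC[C@@](O1)(C)C#Cc2c(OC)c(OC)cc(OC)c2OC | intermediate
18 | (4S)-4-benzyl-1,3-oxazolidin-2-one | O=C1N[C@@H](Cc2ccccc2)CO1 | starting material
19 | acryloyl chloride | C=CC(=O)Cl | starting material
20 | lithium (4S)-4-benzyl-2-oxo-1,3-oxazolidin-3-ide | [Li+].O=C1[N-][C@@H](Cc2ccccc2)CO1 | intermediate (not isolated)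
21 | (4S)-4-benzyl-3-(prop-2-enoyl)-1,3-oxazolidin-2-one | C=CC(=O)N1[C@@H](Cc2ccccc2)COC1=O | intermediate
22 | (4S)-4-benzyl-3-{(2S,4aS,6S)-2,4a,8-trimethyl-2-[(2,3,5,6-tetramethoxyphenyl)ethynyl]-3,4,4a,5,6,7-hexahydro-2H-chromene-6-carbonyl}-1,3-oxazolidin-2-one | O1C2=C(C)C[C@H](C(=O)N3[C@@H](Cc4ccccc4)COC3=O)C[C@]2(C)CC[C@@]1(C)C#Cc5c(OC)c(OC)cc(OC)c5OC | intermediate
23 | lithium (2S,4aS,6S)-2,4a,8-trimethyl-2-[(2,3,5,6-tetramethoxyphenyl)ethynyl]-3,4,4a,5,6,7-hexahydro-2H-chromene-6-carboxylate | O1C2=C(C)C[C@H](C(=O)[O-])C[C@]2(C)CC[C@@]1(C)C#Cc3c(OC)c(OC)cc(OC)c3OC.[Li+] | intermediate (not isolated)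
24 | (1S,3S)-3-[(3S)-3-hydroxy-3-methyl-5-(2,3,5,6-tetramethoxyphenyl)pent-4-yn-1-yl]-3,5-dimethyl-4-oxocyclohexane-1-carboxylic acid (C5 epimers) | O=C1C(C)C[C@H](C(=O)O)C[C@]1(C)CC[C@@](O)(C)C#Cc2c(OC)c(OC)cc(OC)c2OC | intermediate (not isolated)
25 | (1S,3S,5R)-3-[(3S)-3-hydroxy-3-methyl-5-(2,3,5,6-tetramethoxyphenyl)pent-4-yn-1-yl]-3,5-dimethyl-4-oxocyclohexane-1-carboxylic acid | O=C1[C@H](C)C[C@H](C(=O)O)C[C@]1(C)CC[C@@](O)(C)C#Cc2c(OC)c(OC)cc(OC)c2OC | intermediate
26 | (1S,3S,5R)-3-[(3S,4Z)-3-hydroxy-3-methyl-5-(2,3,5,6-tetramethoxyphenyl)pent-4-en-1-yl]-3,5-dimethyl-4-oxocyclohexane-1-carboxylic acid | O=C1[C@H](C)C[C@H](C(=O)O)C[C@]1(C)CC[C@@](O)(C)/C=C\c2c(OC)c(OC)cc(OC)c2OC | intermediate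
27 | (1S,3S,5R)-3-[(3S,4Z)-3-hydroxy-3-methyl-5-(2,3,5,6-tetramethoxyphenyl)pent-4-en-1-yl]-3,5-dimethyl-4-methylidenecyclohexane-1-carboxylic acid | C=C1[C@H](C)C[C@H](C(=O)O)C[C@]1(C)CC[C@@](O)(C)/C=C\c2c(OC)c(OC)cc(OC)c2OC | intermediate
28 | 2-thioxopyridin-1(2H)-yl ester of 27 (Barton ester) | C=C1[C@H](C)C[C@H](C(=O)ON3C=CC=CC3=S)C[C@]1(C)CC[C@@](O)(C)/C=C\c2c(OC)c(OC)cc(OC)c2OC | intermediate (not isolated)
29 | (1Z,3S)-5-[(1R,3R)-1,3-dimethyl-2-methylidenecyclohexyl]-3-methyl-1-(2,3,5,6-tetramethoxyphenyl)pent-1-en-3-ol | C=C1[C@H](C)CCC[C@]1(C)CC[C@@](O)(C)/C=C\c2c(OC)c(OC)cc(OC)c2OC | intermediate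
30 | 3-{(1Z,3S)-5-[(1R,3R)-1,3-dimethyl-2-methylidenecyclohexyl]-3-hydroxy-3-methylpent-1-en-1-yl}-2,5-dimethoxycyclohexa-2,5-diene-1,4-dione | C=C1[C@H](C)CCC[C@]1(C)CC[C@@](O)(C)/C=C\C2=C(OC)C(=O)C=C(OC)C2=O | intermediate
31 | (2S)-2-{2-[(1R,3R)-1,3-dimethyl-2-methylidenecyclohexyl]ethyl}-6-methoxy-2-methyl-2H-chromene-5,8-dione | C=C1[C@H](C)CCC[C@]1(C)CC[C@@]1(C)C=CC2=C(O1)C(=O)C=C(OC)C2=O | intermediate
32 | (2S)-2-{2-[(1R,3R)-1,3-dimethyl-2-methylidenecyclohexyl]ethyl}-6-methoxy-2-methyl-2H-chromene-5,8-diol | C=C1[C@H](C)CCC[C@]1(C)CC[C@@]1(C)C=Cc2c(O)c(OC)cc(O)c2O1 | target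

## Step count and risks

Total steps: 18. Longest linear sequence: 16 steps (steps 1–3, 5–9 and 11–18); steps 4 and 10 are side branches.

Three steps most likely to fail:

Step 11. Bond formation at the fully substituted diene terminus C1' may be slow, or may turn stepwise (Mukaiyama–Michael addition without clean ring closure), which would erode endo and facial control. Fallback: from diene 17, the cycloaddition would be run as a catalytic enantioselective Diels–Alder reaction with the smaller dienophile 2,2,2-trifluoroethyl acrylate. The catalyst would be a triflimide-activated chiral oxazaborolidine (the B-o-tolyl oxazaborolidine of α,α-diphenylprolinol protonated with HNTf2, antipode chosen so that the diene adds to the acrylate α-Si face; CH2Cl2, −78 °C). This should give 2,2,2-trifluoroethyl (2S,4aS,6S)-2,4a,8-trimethyl-2-[(2,3,5,6-tetramethoxyphenyl)ethynyl]-3,4,4a,5,6,7-hexahydro-2H-chromene-6-carboxylate F1. LiOH in THF/H2O should then give lithium carboxylate 23, where the route is rejoined inside step 12.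

Step 17. Addition of the hindered tertiary alkoxide may be reversible without loss of methoxide, or the base may degrade the quinone. Fallback: from quinone 30, selective hydrolysis of the vinylogous ester next to the alkenyl group (dilute NaOH, MeOH/H2O, 0 °C, the usual endgame to 2-hydroxy-5-methoxy-3-substituted benzoquinones) would give 2-hydroxy-3-{(1Z,3S)-5-[(1R,3R)-1,3-dimethyl-2-methylidenecyclohexyl]-3-hydroxy-3-methylpent-1-en-1-yl}-5-methoxycyclohexa-2,5-diene-1,4-dione F2. Tf2O and 2,6-lutidine (CH2Cl2, −78 °C) would convert its acidic enol into 2-{(1Z,3S)-5-[(1R,3R)-1,3-dimethyl-2-methylidenecyclohexyl]-3-hydroxy-3-methylpent-1-en-1-yl}-4-methoxy-3,6-dioxocyclohexa-1,4-dien-1-yl trifluoromethanesulfonate F3. Its far better leaving group should be displaced by the neighbouring tertiary alcohol on warming to 0 °C, giving chromenequinone 31.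

Step 14. The basic ylide may only enolise the hindered, doubly deprotonated keto acid, so that methylenation stalls. Fallback: from keto acid 26, a Peterson olefination. Addition of Me3SiCH2Li/CeCl3 (THF, −78 °C) would give (1S,3S,5R)-4-hydroxy-3-[(3S,4Z)-3-hydroxy-3-methyl-5-(2,3,5,6-tetramethoxyphenyl)pent-4-en-1-yl]-3,5-dimethyl-4-[(trimethylsilyl)methyl]cyclohexane-1-carboxylic acid F4. KH in THF (syn-elimination) should then give methylene acid 27.

Further compounds
F1 | step 11 | 2,2,2-trifluoroethyl (2S,4aS,6S)-2,4a,8-trimethyl-2-[(2,3,5,6-tetramethoxyphenyl)ethynyl]-3,4,4a,5,6,7-hexahydro-2H-chromene-6-carboxylate | O1C2=C(C)C[C@H](C(=O)OCC(F)(F)F)C[C@]2(C)CC[C@@]1(C)C#Cc3c(OC)c(OC)cc(OC)c3OC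
F2 | step 17 | 2-hydroxy-3-{(1Z,3S)-5-[(1R,3R)-1,3-dimethyl-2-methylidenecyclohexyl]-3-hydroxy-3-methylpent-1-en-1-yl}-5-methoxycyclohexa-2,5-diene-1,4-dione | C=C1[C@H](C)CCC[C@]1(C)CC[C@@](O)(C)/C=C\C2=C(O)C(=O)C=C(OC)C2=O
F3 | step 17 | 2-{(1Z,3S)-5-[(1R,3R)-1,3-dimethyl-2-methylidenecyclohexyl]-3-hydroxy-3-methylpent-1-en-1-yl}-4-methoxy-3,6-dioxocyclohexa-1,4-dien-1-yl trifluoromethanesulfonate | C=C1[C@H](C)CCC[C@]1(C)CC[C@@](O)(C)/C=C\C2=C(OS(=O)(=O)C(F)(F)F)C(=O)C=C(OC)C2=O
F4 | step 14 | (1S,3S,5R)-4-hydroxy-3-[(3S,4Z)-3-hydroxy-3-methyl-5-(2,3,5,6-tetramethoxyphenyl)pent-4-en-1-yl]-3,5-dimethyl-4-[(trimethylsilyl)methyl]cyclohexane-1-carboxylic acid (C4 epimers) | C[Si](C)(C)CC1(O)[C@H](C)C[C@H](C(=O)O)C[C@]1(C)CC[C@@](O)(C)/C=C\c2c(OC)c(OC)cc(OC)c2OC
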